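West and south differ in temperature, 22 °C against 37 °C, as well as in loading, so they cannot be laid side by side to show what X does.

| flask | J | X | temperature | remark | time |
|---|---|---|---|---|---|
| west | 0.020 M | 0.0068 mol% | 22 °C | run made earlier |  |
| south | 0.020 M | 0.13 mol% | 37 °C | run made earlier |  |
| summer | 0.020 M | 0.08 mol% | 37 °C |  | 3.0 min |
| noon | 0.020 M | 0.005 mol% | 37 °C |  | 3.0 min |
| midnight | 0.020 M | 0.01 mol% | 37 °C |  | 3.0 min |
| autumn | 0.020 M | 0.006 mol% | 37 °C |  | 3.0 min |
| spring | 0.020 M | 0.06 mol% | 37 °C |  | 3.0 min |
| winter | 0.020 M | 0.02 mol% | 37 °C |  | 3.0 min |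

All six new flasks hold the same c(J), 0.020 M, at 37 °C, and differ in X, so I needed a rule in X. South shares their temperature, but its loading of 0.13 mol% lies above theirs, so I had to reach down from it.

west run (percent of the J charged)

| time / min | D / % | Z / % |
|---|---|---|
| 0.667 | 0.5 | 0 |
| 1.33 | 1.2 | 0 |
| 2.00 | 1.5 | 3.2 |
| 3.00 | 2.4 | 6.3 |

south run (percent of the J charged)

| time / s | D / % | Z / % |
|---|---|---|
| 10.0 | 0 | 3.4 |
| 15.0 | 3.0 | 1.7 |
| 25.0 | 3.4 | 4.2 |
| 50.0 | 15.5 | 6.6 |
| 90.0 | 30.5 | 9.3 |

(scatter of a reading: 1 percentage point)

- the analysis behind the earlier runs scatters by 1 percentage point, standard deviation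

In west, Z stood above D, 6.3 % to 2.4 % at 3.00 min. In south, D stood above Z, 30.5 % to 9.3 % at 90.0 s. The temperature differs between these two runs as well, so this was an assumption and no finding: I assumed that D grows with X and Z does not, which makes the ratio of D to Z, the selectivity factor, proportional to X.

One quantity then carries the flask: the even loading, the loading of X at which D and Z come out equal, read from south as its loading times Z over D. That gave 0.04 mol%, and the share of D is X/(X + even loading). But at 50.0 s the same reckoning gives 0.055 mol%, so this is a drifting reading with scatter, and I took the last one.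

- the flasks by share of D in all that became D or Z, highest first, at 3.0 min (summer / noon / midnight / autumn / spring / winter)
- the same order at 25 min (summer / noon / midnight / autumn / spring / winter)
- the share of D in all that became D or Z of the flask you put first, at 3.0 min
- the share of D in all that became D or Z of the flask you put last, at 3.0 min

The share rises with X, so I ranked the flasks by loading at both times: summer, spring, winter, midnight, autumn, noon. My shares were 66.9 % for summer and 11.2 % for noon.

The forecast gave summer > spring > winter > midnight > autumn > noon at 3.0 min and summer > spring > winter > midnight > autumn > noon at 25 min, with 71 % and 14 %, both above mine, and its ground was “share rises with loading”.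

The flasks give summer > spring > winter > midnight > autumn > noon at 3.0 min and summer > spring > winter > midnight > autumn > noon at 25 min, with 69.8 % for summer and 17.9 % for noon.

    X → G (k = 0.00610 s⁻¹, Ea = 84.0 kJ mol⁻¹)
    J + G → D + G, rate k2*[J]^3*[G]/(1 + ([J]/Kh2)^3) (10.0 mM, k = 2.70 × 10⁷ M⁻³ s⁻¹, Ea = 8.00 kJ mol⁻¹)
    G → E (k = 2.90 × 10⁻⁵ s⁻¹, Ea = 212 kJ mol⁻¹)
    J ⇌ Q (K = 1.20, k = 0.00790 s⁻¹, Ea = 94.0 kJ mol⁻¹, ΔH = −6.00 kJ mol⁻¹)
    J → Z (k = 0.00190 s⁻¹, Ea = 84.0 kJ mol⁻¹)
    (constants at 37 °C)

Summer's own even loading, from D 34.6 % and Z 15.0 % at 3.00 min, is 0.035 mol%, against the 0.04 mol% I read from south. I carried south's value to a further flask, like summer but with 0.2 mol% of X, and it gave a share of 83.3 %. That flask holds D 50.1 % and Z 12.3 % at 3.00 min, a share of 80.3 %.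

The runs were computed for substances that don't exist; scatter was added.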